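Time is what I read first in the north flask: target climbs in a straight line, reaches 16.8% at 3.00 h and 21.3% at 4.00 h, then stands at 21.5% at 6.00 h.

| setting | north | south-west | flask |
|---|---|---|---|
| solid substrate | 0.72 M | 1.1 M | 0.72 M |
| partner | 1 equiv | 1 equiv | 1.00 equiv |
| temperature | 0 °C | −5 °C | 0 °C |
| remark | the very flask that is asked about, followed so far | run made earlier |  |
| time |  |  | 10 h |

- north (time / h: target / %): 0.833: 4.1; 1.33: 8.2; 2.00: 11.2; 3.00: 16.8; 4.00: 21.3; 6.00: 21.5; 10.0: 20.5
- south-west (time / h: target / %): 0.333: 1.1; 0.500: 1.5; 0.667: 2.4; 1.00: 3.9; 1.50: 5.7; 2.50: 9.5; 4.00: 14.8

(each reading ± 0.5 percentage points)

- a species is counted by the solid substrate in it: one self-condensation product or side product counts as two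
- given per volume of solution although it is solid: solid substrate
- target taken out counts as made
- candidate steps: solid substrate + target -> side product; 2 solid substrate -> self-condensation product; dissolved substrate + partner -> target; solid substrate <-> dissolved substrate
- at the start none of the solid substrate is in solution
- additions bring no volume worth counting

- maple: at 10 h add partner, 50.0% of the amount charged, then wait 20 h
- larch: change nothing and wait 20 h more
- alder: at 10 h raise the temperature by 15 K, then wait 20 h
- birch: at 10 h take out 90% of the target then present, then wait 20 h

- target, in percent of the solid substrate first charged, at 10 h
- the remedy with the largest gain of target, or "none" below 2 percentage points (maple / larch / alder / birch / none)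
- target present, with what was taken out counted in, in percent of the solid substrate first charged, after larch
- target present, with what was taken out counted in, in percent of the solid substrate first charged, after alder

The candidate steps are dissolving, dissolved substrate with partner to target, self-condensation of solid substrate, and solid substrate with target to side product.

A straight line means a constant rate, and a constant rate integrates in one step: [target] = f·t. I define the feed f, the target made per litre per hour while the line is straight. The reading at 4.00 h may already lie past the bend, so I take the one at 3.00 h, which gives 0.0403 M/h. The south-west run gives 0.0407 M/h, but it is colder and richer, so that match may be two shifts cancelling, and I don't lean on it.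

The last three north readings average 21.1%. Dividing that amount by f puts my estimate of the stop at τ = 3.77 h, just before the reading at 4.00 h, so I read the bend as sharp.

Is the last reading a real decline? It is down 1 percentage point, against 0.71 points of scatter on a difference, so I can't call it one. Could partner be what stops the line? That plateau leaves roughly 78.9% of partner, less whatever target went on to side product, so partner is not the limiting reagent. I therefore commit to about 21.1% now and after waiting or heating, with no remedy worth taking.

The forecast gives 21% (20.3% to 21.7%), 21% after larch, 21% after alder, and none as best, on the ground that “The stop must mean the solid is gone”.

    solid substrate + target → side product (k = 0.841 /M/h, Ea = 73.0 kJ/mol)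
    2 solid substrate → self-condensation product (k = 1.35 /M/h, Ea = 57.0 kJ/mol)
    dissolved substrate + partner → target (k = 93.3 /M/h, Ea = 62.0 kJ/mol)
    solid substrate ⇌ dissolved substrate, rate k4*(cs4 - [dissolved substrate]) while solid is left; crystals form when [dissolved substrate] > cs4 (solubility = 0.0920 M, k = 0.524 /h)
    (constants at 0 °C)

The simulation gives 21.6% for the north flask, 21.6% after larch, 21.6% after alder, and none as best. In this flask half of the self-condensation turnover up to 10 h is done by 0.305 h, sooner than half of the target-forming turnover at 1.85 h, and by 5.00 h solid substrate stands at 0%, with 73.0% in self-condensation product. Divided by f, this flask's target comes to 3.86 h, and that of the flask with 2.9 M of solid substrate, whose 5.66% is 0.164 M of target, comes to 4.07 h.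

(All runs were generated by integration from invented constants, and the scatter is random.)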